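The tetrahydrofuran O1–C2 bond is the strategic disconnection. C2 is the benzylic carbon para to the oxygen at C4 of ring A (the guaiacyl ring that later carries the glycerol ether), and O1 is a primary hydroxyl four atoms away. The precursor is therefore the open-chain, twofold-symmetric lignan diol (−)-secoisolariciresinol, desymmetrised as its mono-allyl ether. DDQ turns the free-phenol ring into a para-quinone methide that the remote CH2OH captures. In one operation this builds the ring, sets C2 trans to C3, and distinguishes the two aryl rings and the two hydroxymethyl arms. The liberated phenol is then elaborated by an Evans syn-aldol into the threo-(7S,8S) arylglycerol ether.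

Key step: step 2

Remark: locants are tetrahydrofuran O1, C2 (ring A), C3 (CH2OH), C4 (benzyl carrying ring B), C5, and glycerol chain C7''(OH)–C8''(OAr)–C9''(OH) on ring C; open-chain precursors keep the lignan locants C7/C8/C9 (ring A side) and C7'/C8'/C9' (ring B side); compounds 1, 5 and 8 are taken as purchasable.

Step 1
Reactants: 1 (−)-secoisolariciresinol
Product: 2 mono-O-allyl secoisolariciresinol
Conditions: allyl bromide (0.9–1.0 equiv), K2CO3 (1.1 equiv), acetone, reflux; chromatographic separation from recovered 1 and bis-ether
Reagents that add atoms: allyl bromide, C=CCBr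
Why: Williamson etherification in which K2CO3 ionises only the phenols, and because the two phenols of 1 are homotopic, mono-allylation with limiting allyl bromide should give one constitutional product; no stereocentre is touched.

Step 2
Reactants: 2 mono-O-allyl secoisolariciresinol
Product: 4 4'-O-allyl tetrahydrofuran lignan, via para-quinone methide 3 (not isolated)
Conditions: DDQ (1.05 equiv), 1,4-dioxane, 15 °C to rt
Reagents that add atoms: none
Why: DDQ removes hydride from the benzylic C7–H of the only free 4-hydroxy-3-methoxybenzyl ring (ring A) through its charge-transfer complex and gives para-quinone methide 3, whose methide carbon is then attacked by the hydroxyl oxygen of the far hydroxymethyl arm (C9') with rearomatisation of ring A. The closest known reaction type is the DDQ dehydrogenation of 4-alkylguaiacols to quinone methides that are trapped by alcohols, the laboratory counterpart of furan-ring formation in lignan biosynthesis. The tetrahydrofuran closes in a 5-exo-trig oxa-1,6-addition, since the methide C=C lies outside the new ring. The new stereocentre C2 (S) is controlled by the neighbouring C3 stereocentre: the aryl group takes the face opposite to the C3 hydroxymethyl and C4 benzyl groups, and because the addition is reversible under the weakly acidic hydroquinone the 2,3-trans product is also the thermodynamic one. The step needs chemoselectivity between the two arenes and between the two hydroxymethyl groups: ring B is an allyl ether and cannot become a quinone methide, which also prevents a second closure to a furofuran, and only the hydroxymethyl on the carbon remote from C7 can reach it through a five-membered ring, whereas the other would give an oxetane. O-attack should outrun Friedel–Crafts attack of ring B on the methide carbon as long as strong acid is absent and DDQ is not used in excess.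

Step 3
Reactants: 4 4'-O-allyl tetrahydrofuran lignan; 5 (R)-4-benzyl-3-(chloroacetyl)oxazolidin-2-one
Product: 7 aryloxyacetyl imide acetate, via hydroxy imide 6 (not isolated)
Conditions: K2CO3 (1.5 equiv), DMF, rt; then Ac2O (2 equiv), Et3N, DMAP (cat.), rt, same flask
Reagents that add atoms: acetic anhydride, CC(=O)OC(C)=O
Why: Williamson O-alkylation of the ring A phenoxide at the carbonyl-activated chloromethyl carbon (SN2), followed by DMAP-catalysed acetylation of the one remaining hydroxyl so that no free OH meets the boron triflate of the next step; no stereocentre is formed or touched.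

Step 4
Reactants: 7 aryloxyacetyl imide acetate; 8 4-(allyloxy)-3-methoxybenzaldehyde
Product: 11 syn-aldol adduct, via Z-dibutylboron enolate 9 (not isolated), via dibutylboron aldolate 10 (not isolated)
Conditions: Bu2BOTf (1.2 equiv), iPr2NEt (1.4 equiv), CH2Cl2, −78 to 0 °C; then 8, −78 to 0 °C; pH 7 buffer, MeOH, 30% H2O2, 0 °C
Reagents that add atoms: none
Why: Evans syn-aldol in which Z-boron enolate 9 reacts through a closed Zimmerman–Traxler chair and the (R)-benzyl group of the dipole-opposed oxazolidinone blocks one enolate face, which should give the syn (threo) adduct whose new α-carbon (R by CIP in the imide) and carbinol carbon (S) become C8'' (S) and C7'' (S) of the target, the auxiliary overriding the remote ring stereocentres.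

Step 5
Reactants: 11 syn-aldol adduct
Product: 12 bis-O-allyl triol
Conditions: LiBH4 (5 equiv), MeOH (5 equiv), THF, 0 °C to rt
Reagents that add atoms: none
Why: reductive cleavage of the N-acyl oxazolidinone at the exocyclic carbonyl by LiBH4 gives the C9'' primary alcohol and the same reagent reduces off the acetate, freeing the C3 hydroxymethyl; the C7''/C8'' stereocentres are not epimerisable under these non-enolising conditions.

Step 6
Reactants: 12 bis-O-allyl triol
Product: 13 target compound (CNP0226724.1)
Conditions: Pd(PPh3)4 (5 mol %), morpholine (10 equiv), degassed THF, rt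
Reagents that add atoms: none
Why: Tsuji–Trost deallylation in which zerovalent palladium ionises each aryl allyl ether to a π-allyl complex and phenoxide while morpholine captures the allyl group, a method that leaves the benzylic C2–O1 and C7''–OH bonds untouched where hydrogenolysis would endanger them.

Compound list
1 | (−)-secoisolariciresinol, (2R,3R)-2,3-bis(4-hydroxy-3-methoxybenzyl)butane-1,4-diol | COc1cc(C[C@H]([C@@H](Cc2ccc(O)c(OC)c2)CO)CO)ccc1O | starting material
2 | mono-O-allyl secoisolariciresinol, (2R,3R)-2-[4-(allyloxy)-3-methoxybenzyl]-3-(4-hydroxy-3-methoxybenzyl)butane-1,4-diol | C=CCOc1ccc(C[C@H]([C@@H](Cc2ccc(O)c(OC)c2)CO)CO)cc1OC | intermediate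
3 | para-quinone methide of 2 (ring A as 2-methoxy-4-alkylidenecyclohexa-2,5-dien-1-one, side-chain stereocentres as in 2) | COC1=CC(=C[C@@H](CO)[C@H](CO)Cc2ccc(OCC=C)c(OC)c2)C=CC1=O | intermediate
4 | (2S,3R,4R)-4-[4-(allyloxy)-3-methoxybenzyl]-2-(4-hydroxy-3-methoxyphenyl)-3-(hydroxymethyl)tetrahydrofuran | COc1cc(C[C@H]2CO[C@H](c3ccc(O)c(OC)c3)[C@H]2CO)ccc1OCC=C | intermediate
5 | (R)-4-benzyl-3-(chloroacetyl)oxazolidin-2-one | O=C(CCl)N1C(=O)OC[C@H]1Cc2ccccc2 | starting material
6 | hydroxy imide: 4 with the ring A phenol oxygen carrying CH2C(=O)–N of (R)-4-benzyloxazolidin-2-one, C3 hydroxymethyl free | COc1cc(C[C@H]2CO[C@H](c3ccc(OCC(=O)N4C(=O)OC[C@H]4Cc5ccccc5)c(OC)c3)[C@H]2CO)ccc1OCC=C | intermediate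
7 | aryloxyacetyl imide acetate: 6 with the C3 hydroxymethyl as its acetate | COc1cc(C[C@H]2CO[C@H](c3ccc(OCC(=O)N4C(=O)OC[C@H]4Cc5ccccc5)c(OC)c3)[C@H]2COC(C)=O)ccc1OCC=C | intermediate
8 | 4-(allyloxy)-3-methoxybenzaldehyde (O-allylvanillin) | C=CCOc1ccc(C=O)cc1OC | starting material
9 | Z-dibutylboron enolate of 7 (aryloxy group cis to the O–BBu2 group) | COc1cc(C[C@H]2CO[C@H](c3ccc(O/C=C(\OB(CCCC)CCCC)N4C(=O)OC[C@H]4Cc5ccccc5)c(OC)c3)[C@H]2COC(C)=O)ccc1OCC=C | intermediate
10 | dibutylboron aldolate: 11 with its carbinol oxygen bound to BBu2 | COc1cc(C[C@H]2CO[C@H](c3ccc(O[C@@H](C(=O)N4C(=O)OC[C@H]4Cc5ccccc5)[C@@H](OB(CCCC)CCCC)c6ccc(OCC=C)c(OC)c6)c(OC)c3)[C@H]2COC(C)=O)ccc1OCC=C | intermediate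
11 | syn-aldol adduct, (R)-4-benzyl-3-{(2R,3S)-3-[4-(allyloxy)-3-methoxyphenyl]-3-hydroxy-2-(aryloxy)propanoyl}oxazolidin-2-one, aryloxy = 4-[(2S,3R,4R)-3-(acetoxymethyl)-4-(4-(allyloxy)-3-methoxybenzyl)tetrahydrofuran-2-yl]-2-methoxyphenoxy | COc1cc(C[C@H]2CO[C@H](c3ccc(O[C@@H](C(=O)N4C(=O)OC[C@H]4Cc5ccccc5)[C@@H](O)c6ccc(OCC=C)c(OC)c6)c(OC)c3)[C@H]2COC(C)=O)ccc1OCC=C | intermediate
12 | bis-O-allyl triol, (1S,2S)-1-[4-(allyloxy)-3-methoxyphenyl]-2-{4-[(2S,3R,4R)-4-(4-(allyloxy)-3-methoxybenzyl)-3-(hydroxymethyl)tetrahydrofuran-2-yl]-2-methoxyphenoxy}propane-1,3-diol | COc1cc(C[C@H]2CO[C@H](c3ccc(O[C@@H](CO)[C@@H](O)c4ccc(OCC=C)c(OC)c4)c(OC)c3)[C@H]2CO)ccc1OCC=C | intermediate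
13 | target, (1S,2S)-1-(4-hydroxy-3-methoxyphenyl)-2-{4-[(2S,3R,4R)-4-(4-hydroxy-3-methoxybenzyl)-3-(hydroxymethyl)tetrahydrofuran-2-yl]-2-methoxyphenoxy}propane-1,3-diol | COc1cc(C[C@H]2CO[C@H](c3ccc(O[C@@H](CO)[C@@H](O)c4ccc(O)c(OC)c4)c(OC)c3)[C@H]2CO)ccc1O | target

Total step count: 6. Longest linear sequence: 6 steps (1 to 13); 5 and 8 enter as purchased reagents.

Steps most likely to fail

Step 2. The quinone methide or the product may be consumed by a second hydride abstraction at the newly formed benzylic ether C–H, ring B may attack the methide carbon (aryltetralin formation), and trans control may be incomplete under purely kinetic conditions. The fallback separates oxidation from ring closure. It sets out from 2: DDQ in methanol at 0 °C lets the solvent capture the quinone methide and should give the benzylic methyl ether, 7-methoxy mono-O-allyl secoisolariciresinol F1 (both C7 epimers). F1 is then cyclised without oxidant by catalytic pyridinium p-toluenesulfonate in CH2Cl2: loss of methanol regenerates the benzylic cation and the thermodynamically preferred 2,3-trans ring closes. The fallback comes back to the route at 4.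

Step 4. Enolisation of the α-aryloxy imide may be incomplete or unselective on a large Lewis-basic substrate, syn or facial selectivity may erode, and the electron-rich benzylic aldolate may undergo retro-aldol cleavage during work-up. The fallback sets both glycerol stereocentres by reduction instead of C–C bond formation and sets out from 4 and 8. Aldehyde 8 is homologated with ethyl diazoacetate and catalytic SnCl2 (Roskamp reaction) to the β-keto ester F2, which N-chlorosuccinimide converts into the α-chloro-β-keto ester F3. F3 alkylates phenol 4 (K2CO3, acetone, rt) to the configurationally labile α-aryloxy-β-keto ester F4. Asymmetric transfer hydrogenation with dynamic kinetic resolution (RuCl(p-cymene)[(R,R)-TsDPEN], HCO2H/Et3N, rt) should give the syn hydroxy ester F5; the (R,R) catalyst is the antipode predicted by the aryl-ketone model for the 7''S carbinol. LiBH4 reduction of the ester then comes back to the route at 12.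

Step 3. Acyl transfer from the imide carbonyl to the phenoxide (loss of the auxiliary) may compete with substitution at the chloromethyl carbon. The fallback attaches the two-carbon unit first and the auxiliary afterwards and sets out from 4. Williamson reaction with sodium chloroacetate (K2CO3, DMF, 60 °C, then acidification) should give the aryloxyacetic acid F6. Ac2O/pyridine followed by aqueous work-up gives the acetoxy acid F7. Activation as the mixed pivalic anhydride F8 (PivCl, Et3N, THF, −20 °C), followed by (R)-4-benzyloxazolidin-2-one and LiCl in the same flask, gives the imide and comes back to the route at 7.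

Further compounds
F1 | step 2 | 7-methoxy mono-O-allyl secoisolariciresinol (2 with OMe on the benzylic carbon of ring A, both epimers) | COC(c1ccc(O)c(OC)c1)[C@@H](CO)[C@H](CO)Cc1ccc(OCC=C)c(OC)c1
F2 | step 4 | ethyl 3-[4-(allyloxy)-3-methoxyphenyl]-3-oxopropanoate | CCOC(=O)CC(=O)c1ccc(OCC=C)c(OC)c1
F3 | step 4 | ethyl 2-chloro-3-[4-(allyloxy)-3-methoxyphenyl]-3-oxopropanoate | CCOC(=O)C(Cl)C(=O)c1ccc(OCC=C)c(OC)c1
F4 | step 4 | α-aryloxy-β-keto ester (F2 carrying at its α-carbon the ring A phenoxy group of 4, α-epimers) | COc1cc(C[C@H]2CO[C@H](c3ccc(OC(C(=O)OCC)C(=O)c4ccc(OCC=C)c(OC)c4)c(OC)c3)[C@H]2CO)ccc1OCC=C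
F5 | step 4 | syn hydroxy ester, ethyl (2R,3S)-3-[4-(allyloxy)-3-methoxyphenyl]-3-hydroxy-2-(aryloxy)propanoate with the aryloxy group of F4 | COc1cc(C[C@H]2CO[C@H](c3ccc(O[C@@H](C(=O)OCC)[C@@H](O)c4ccc(OCC=C)c(OC)c4)c(OC)c3)[C@H]2CO)ccc1OCC=C
F6 | step 3 | aryloxyacetic acid (4 with OCH2CO2H on ring A, C3 hydroxymethyl free) | COc1cc(C[C@H]2CO[C@H](c3ccc(OCC(=O)O)c(OC)c3)[C@H]2CO)ccc1OCC=C
F7 | step 3 | acetoxy acid (F6 with the C3 hydroxymethyl as its acetate) | COc1cc(C[C@H]2CO[C@H](c3ccc(OCC(=O)O)c(OC)c3)[C@H]2COC(C)=O)ccc1OCC=C
F8 | step 3 | mixed pivalic anhydride of F7 | COc1cc(C[C@H]2CO[C@H](c3ccc(OCC(=O)OC(=O)C(C)(C)C)c(OC)c3)[C@H]2COC(C)=O)ccc1OCC=C
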